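In a one-step world the starting material falls towards zero while its product piles up, and the first reading of the north-east run, charged with 0.025 M, looked like that: at 10.0 s I read 7% of the starting material and 52% target.

| flask | starting material | remark | time |
|---|---|---|---|
| north-east | 0.025 M | run made earlier |  |
| flask | 0.050 M |  | 15 min |

north-east run (percent of the starting material charged)

| time / s | starting material / % | target / % |
|---|---|---|
| 10.0 | 7 | 52 |
| 12.0 | 3 | 55 |
| 20.0 | 3 | 49 |
| 30.0 | 4 | 44 |
| 50.0 | 3 | 36 |
| 90.0 | 7 | 30 |

(scatter of a reading: 1.5 percentage points)

- the reaction counts as stopped when no species that holds the starting material changes by six tenths of a point or more over the second half of the time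

* the state of affairs at 15 min: stopped, and by what, or still going (all of the starting material has reacted / it is still moving / forward and back rates have come level)
* share of the starting material used up at 15 min
* target at 15 min, in percent of the starting material charged
* isomer of the product at 15 min, in percent of the starting material charged

At 12.0 s the north-east run read 55% target, and the rest of the balance, 42.0%, which I took for isomer of the product, was smaller. That early lead of the target looks like kinetic control. By 90.0 s the north-east run read 30% target and a rest of 63.0%, which I read as thermodynamic control taking over, yet the readings of the starting material no longer fell.

The last 5 readings of the north-east run show no fall, so I replaced that stretch of the curve by its mean, the resting share of starting material: 4.00%. The error of that mean is 0.67 percentage points, but the reading at 90.0 s stands 3 points above it, against a scatter of 1.5 points, so the flatness is a judgement.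

The new flask holds twice the charge, 0.050 M, and runs ten times as long as the last reading, 15 min. I assumed first-order steps, which one charge cannot test; the resting share then stays put, so I expected forward and back rates level and 96.0% used up.

The forecast said forward and back rates have come level, with 96% used up, 27% target and 69% isomer of the product, holding that the “equilibrium position should not depend on the doubled concentration”.

In the flask forward and back rates have come level, with 97.1% used up, 28.7% target and 63.2% isomer of the product.

    starting material ⇌ third isomer (K = 1.80, k = 1.30 s⁻¹)
    starting material ⇌ target (K = 10.0, k = 0.820 s⁻¹)
    starting material ⇌ isomer of the product (K = 22.0, k = 0.300 s⁻¹)

The isomer of the product in the flask stands 5.8 points under the forecast, and at 15.0 min the flask also held 5.17% third isomer. Carried to a neighbour flask charged with 0.20 M, on the same assumption of first-order steps, the resting share of 4.00% gave 96.0% used up; at 15.0 min that neighbour flask had 97.1% used up, with 2.9% of its starting material left.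

The numbers in the tables stem from a simulated flask on assumed constants; scatter was added.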